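**Strategy.** Both prenyl groups are disconnected at C1''–C2'' (on C6, ring A) and C1'''–C2''' (on C3', ring B). Each benzylic CH2 sits ortho to a free phenol (O5 and O7 on ring A, O4' on ring B) and can therefore serve as the terminus of an ortho-quinone methide. The precursor is the unprotected isoflavone 20 with CH2OMe at C6 and C3'. Heated with 2-methylprop-1-enylboronic acid 21, it should lose methanol twice and accept two isobutenyl groups, giving the target without any later step. The CH2OMe groups come from aryllithium/MOMCl alkylations. Ring C is closed through the only free oxygen, para to the ring A CH2OMe, which fixes 6-substitution.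

Key step: step 11

Remark: the ring A ether of 20 (donor oxygens O5, O7 and O1 ortho/para to C6) is assumed to ionise before the ring B ether, which only sets the order of 22–24 and not the product; 7–9, 13–15 and 18 are racemic at centres that are erased before 20. (MOM = CH2OCH3, EE = 1-ethoxyethyl.)

Step 1
Reactants: 1 resorcinol
Product: 2 1,3-bis(methoxymethoxy)benzene
Conditions: MOMCl (2.5 equiv), iPr2NEt (3 equiv), CH2Cl2, 0 °C to rt
Reagents that add atoms: chloromethyl methyl ether (MOMCl), COCCl
Why: Routine O-alkylation of both phenols with an α-chloro ether gives the bis-acetal whose oxygens later direct lithiation.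

Step 2
Reactants: 2 1,3-bis(methoxymethoxy)benzene
Product: 4 2-(methoxymethyl)-1,3-bis(methoxymethoxy)benzene, via 2-lithio-1,3-bis(methoxymethoxy)benzene 3 (not isolated)
Conditions: n-BuLi (1.1 equiv), THF, 0 °C, 1 h; MOMCl (1.3 equiv), −78 °C to rt
Reagents that add atoms: chloromethyl methyl ether, COCCl; n-butyllithium, [Li]CCCC (Li in 3 only)
Why: Directed ortho-metalation takes place at C2 between the two cooperating OMOM groups, and the aryllithium displaces chloride from MOMCl (SN2) to give the benzyl methyl ether.

Step 3
Reactants: 4 2-(methoxymethyl)-1,3-bis(methoxymethoxy)benzene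
Product: 6 3,5-bis(methoxymethoxy)-4-(methoxymethyl)phenol, via aryl pinacol boronate 5 (not isolated)
Conditions: [Ir(OMe)(cod)]2 (1.5 mol %), 4,4'-di-tert-butyl-2,2'-bipyridine (3 mol %), B2pin2 (1.0 equiv), THF, 80 °C; then 30% H2O2, aq NaOH, 0 °C; work-up at pH 7, product used without acidic contact
Reagents that add atoms: hydrogen peroxide, OO; bis(pinacolato)diboron, CC1(C)OB(OC1(C)C)B1OC(C)(C)C(C)(C)O1 (Bpin in 5 only)
Why: Sterically governed iridium-catalysed C–H borylation of a 1,2,3-trisubstituted benzene can reach only C5–H, the one hydrogen without an ortho neighbour, and boronate oxidation then places the oxygen para to the CH2OMe group, so the two remaining ring positions are equivalent.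

Step 4
Reactants: 6 3,5-bis(methoxymethoxy)-4-(methoxymethyl)phenol
Product: 7 5-(1-ethoxyethoxy)-2-(methoxymethyl)-1,3-bis(methoxymethoxy)benzene (racemic)
Conditions: CH3CH(Cl)OEt (1.3 equiv), iPr2NEt (2 equiv), CH2Cl2, 0 °C
Reagents that add atoms: 1-chloroethyl ethyl ether, CCOC(C)Cl
Why: Base-mediated O-alkylation with an α-chloro ether masks the phenol without the acid that the electron-rich para-hydroxybenzyl ether 6 would not tolerate, and installs an acetal far more acid-labile than MOM, whose new centre is racemic and is removed in step 5.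

Step 5
Reactants: 7 5-(1-ethoxyethoxy)-2-(methoxymethyl)-1,3-bis(methoxymethoxy)benzene
Product: 10 1-[6-hydroxy-2,4-bis(methoxymethoxy)-3-(methoxymethyl)phenyl]ethanone, via aryllithium 8 (not isolated), via EE-protected ketone 9 (not isolated)
Conditions: n-BuLi (1.15 equiv), THF, 0 °C, 1 h; MeC(O)N(OMe)Me (1.5 equiv), −78 to 0 °C; H2O; crude product in MeOH, pyridinium p-toluenesulfonate (10 mol %), rt
Reagents that add atoms: N-methoxy-N-methylacetamide, CC(=O)N(C)OC; n-butyllithium, [Li]CCCC (Li in 8 only)
Why: Directed ortho-metalation at either of the two equivalent positions flanked by OEE and OMOM, Weinreb ketone synthesis and selective methanolysis of the acetaldehyde-type acetal (much faster than that of the formaldehyde-type MOM acetals) leave one free OH, ortho to the ketone and para to the CH2OMe.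

Step 6
Reactants: 11 4-hydroxy-2-methoxybenzaldehyde
Product: 12 2-methoxy-4-(methoxymethoxy)benzaldehyde
Conditions: MOMCl (1.3 equiv), iPr2NEt (2 equiv), CH2Cl2, 0 °C to rt
Reagents that add atoms: chloromethyl methyl ether, COCCl
Why: Simple O-alkylation of the only phenol, with the OMe/OH differentiation of ring B bought in with the starting material.

Step 7
Reactants: 12 2-methoxy-4-(methoxymethoxy)benzaldehyde
Product: 16 2-methoxy-3-(methoxymethyl)-4-(methoxymethoxy)benzaldehyde, via lithium amino alkoxide 13 (not isolated), via C3-lithiated amino alkoxide 14 (not isolated), via C3-methoxymethylated amino alkoxide 15 (not isolated)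
Conditions: lithium 4-methylpiperazin-1-ide (1.1 equiv, from N-methylpiperazine and n-BuLi), THF, −20 °C; n-BuLi (2 equiv), −20 °C, 3 h; MOMCl (4 equiv), −78 °C to rt; H2O, 0 °C
Reagents that add atoms: chloromethyl methyl ether, COCCl; lithium 4-methylpiperazin-1-ide, [Li]N1CCN(C)CC1 (atoms in 13–15 only); n-butyllithium, [Li]CCCC (Li in 14 only)
Why: The lithium amide masks the aldehyde in situ as a weakly directing α-amino alkoxide, directed ortho-metalation then occurs at C3 between the cooperating OMe and OMOM groups, MOMCl alkylates the aryllithium and water releases the aldehyde, so the racemic carbinolamine centre is lost on work-up.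

Step 8
Reactants: 10 1-[6-hydroxy-2,4-bis(methoxymethoxy)-3-(methoxymethyl)phenyl]ethanone; 16 2-methoxy-3-(methoxymethyl)-4-(methoxymethoxy)benzaldehyde
Product: 17 (E)-1-[6-hydroxy-2,4-bis(methoxymethoxy)-3-(methoxymethyl)phenyl]-3-[2-methoxy-3-(methoxymethyl)-4-(methoxymethoxy)phenyl]prop-2-en-1-one
Conditions: KOH (10 equiv), MeOH, rt, 36 h
Reagents that add atoms: none
Why: The Claisen–Schmidt condensation, well established for 2-hydroxy-4,6-bis(MOM-oxy)acetophenones, gives the E-enone under thermodynamic control, and methanol as solvent makes any exchange at the benzylic ethers degenerate.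

Step 9
Reactants: 17 the E-chalcone
Product: 18 1-[6-hydroxy-2,4-bis(methoxymethoxy)-3-(methoxymethyl)phenyl]-3,3-dimethoxy-2-[2-methoxy-3-(methoxymethyl)-4-(methoxymethoxy)phenyl]propan-1-one (racemic)
Conditions: Tl(NO3)3·3H2O (1.1 equiv), MeOH/HC(OMe)3 (3:1), 0 °C to rt; filtration of TlNO3; NaHCO3 wash
Reagents that add atoms: methanol, CO
Why: The oxidative 1,2-aryl migration of a 2'-hydroxychalcone with trivalent thallium (methoxythallation, then shift of the electron-rich 2,4-dioxygenated ring B from Cβ to Cα as monovalent thallium departs) is the classical chalcone-to-isoflavone rearrangement and gives the β-keto acetal, whose new centre is racemic and vanishes in step 10.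

Step 10
Reactants: 18 the β-keto acetal
Product: 20 5,7,4'-trihydroxy-2'-methoxy-6,3'-bis(methoxymethyl)isoflavone, via tris-MOM isoflavone 19 (not isolated)
Conditions: HCl in MeOH (0.5 M), substrate 0.01 M, rt 1 h, then 45 °C
Reagents that add atoms: none
Why: Acid-catalysed acetal exchange lets the only free phenol attack the oxocarbenium carbon and loss of methanol gives isoflavone 19 at rt, before the slower MOM methanolysis at 45 °C frees O5, O7 and O4', while in dilute methanol any ionisation of the two ArCH2OMe groups merely regenerates them.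

Step 11
Reactants: 20 5,7,4'-trihydroxy-2'-methoxy-6,3'-bis(methoxymethyl)isoflavone; 21 2-methylprop-1-enylboronic acid
Product: 25 2'-methoxylupalbigenin, via ring A ortho-quinone methide 22 (not isolated), via 6-prenyl monoether 23 (not isolated), via ring B ortho-quinone methide 24 (not isolated)
Conditions: 21 (6 equiv), 2,2'-biphenol (20 mol %), 4 Å MS, PhMe/1,4-dioxane (4:1), 90 to 105 °C, 20 added in dioxane over 6 h (syringe pump), then 12 h; H2O work-up
Reagents that add atoms: 2-methylprop-1-enylboronic acid (21), CC(C)=CB(O)O
Why: Proposed new method: each ArCH2OMe lies ortho to a free phenol, so exchange of that phenol onto boron (the boronic acid or its biphenol ester) puts a Lewis acid beside the ether oxygen, methanol leaves into the sieves and an ortho-quinone methide forms with its oxygen still on boron. The tetracoordinate boronate hands its isobutenyl group to the exocyclic CH2 through a six-membered transition state, forming C1''–C2'' and later C1'''–C2''' and rearomatising each ring, and a stepwise attack of CH2 on the boron-bearing alkene carbon (tertiary β-boryl cation, then deborylation) would end in the same prenyl group. The closest known reaction type is the biphenol-catalysed 1,4-addition of alkenyl boronates to aryl-substituted ortho-quinone methides released from ortho-hydroxybenzyl ethers, and what is new here is the unsubstituted CH2 terminus and two such events in one flask. No ring is closed and no stereocentre arises. The step needs attack at CH2 in preference to chromone C2 and to quinone methide dimerisation: O=C–C=CH2 of the quinone methide is locked s-cis and fits the cyclic transfer, the chromone enone O4=C4–C3=C2 is locked s-trans so that a boron on O4 cannot reach C2, and slow addition of 20 into excess 21 keeps the free quinone methide dilute. The ring A ether, with three oxygen donors, should ionise first and the ring B ether at the higher temperature, hence 22, 23 and 24 in that order.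

**Compound list**
1 | resorcinol | Oc1cccc(O)c1 | starting material
2 | 1,3-bis(methoxymethoxy)benzene | COCOc1cccc(OCOC)c1 | intermediate
3 | 2-lithio-1,3-bis(methoxymethoxy)benzene (in situ) | [Li]c1c(OCOC)cccc1OCOC | intermediate
4 | 2-(methoxymethyl)-1,3-bis(methoxymethoxy)benzene | COCOc1cccc(OCOC)c1COC | intermediate
5 | 2-[3,5-bis(methoxymethoxy)-4-(methoxymethyl)phenyl]-4,4,5,5-tetramethyl-1,3,2-dioxaborolane (in situ) | COCOc1cc(B2OC(C)(C)C(C)(C)O2)cc(OCOC)c1COC | intermediate
6 | 3,5-bis(methoxymethoxy)-4-(methoxymethyl)phenol | COCOc1cc(O)cc(OCOC)c1COC | intermediate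
7 | 5-(1-ethoxyethoxy)-2-(methoxymethyl)-1,3-bis(methoxymethoxy)benzene (racemic) | CCOC(C)Oc1cc(OCOC)c(COC)c(OCOC)c1 | intermediate
8 | aryllithium of 7, lithiated between OEE and OMOM (in situ, racemic) | [Li]c1c(OC(C)OCC)cc(OCOC)c(COC)c1OCOC | intermediate
9 | 1-[2-(1-ethoxyethoxy)-4,6-bis(methoxymethoxy)-5-(methoxymethyl)phenyl]ethanone (in situ, racemic) | CCOC(C)Oc1cc(OCOC)c(COC)c(OCOC)c1C(C)=O | intermediate
10 | 1-[6-hydroxy-2,4-bis(methoxymethoxy)-3-(methoxymethyl)phenyl]ethanone | CC(=O)c1c(O)cc(OCOC)c(COC)c1OCOC | intermediate
11 | 4-hydroxy-2-methoxybenzaldehyde | COc1cc(O)ccc1C=O | starting material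
12 | 2-methoxy-4-(methoxymethoxy)benzaldehyde | COCOc1ccc(C=O)c(OC)c1 | intermediate
13 | lithium [2-methoxy-4-(methoxymethoxy)phenyl](4-methylpiperazin-1-yl)methanolate (in situ, racemic) | [Li]OC(N1CCN(C)CC1)c1ccc(OCOC)cc1OC | intermediate
14 | C3-lithiated form of 13 (in situ, racemic) | [Li]OC(N1CCN(C)CC1)c1ccc(OCOC)c([Li])c1OC | intermediate
15 | C3-methoxymethylated amino alkoxide (in situ, racemic) | [Li]OC(N1CCN(C)CC1)c1ccc(OCOC)c(COC)c1OC | intermediate
16 | 2-methoxy-3-(methoxymethyl)-4-(methoxymethoxy)benzaldehyde | COCOc1ccc(C=O)c(OC)c1COC | intermediate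
17 | (E)-chalcone from 10 and 16 | COCOc1ccc(/C=C/C(=O)c2c(O)cc(OCOC)c(COC)c2OCOC)c(OC)c1COC | intermediate
18 | 2-aryl-3,3-dimethoxypropan-1-one (β-keto acetal, racemic) | COCOc1ccc(C(C(OC)OC)C(=O)c2c(O)cc(OCOC)c(COC)c2OCOC)c(OC)c1COC | intermediate
19 | 5,7,4'-tris(methoxymethoxy)-2'-methoxy-6,3'-bis(methoxymethyl)isoflavone (in situ) | COCOc1ccc(-c2coc3cc(OCOC)c(COC)c(OCOC)c3c2=O)c(OC)c1COC | intermediate
20 | 5,7,4'-trihydroxy-2'-methoxy-6,3'-bis(methoxymethyl)isoflavone | COCc1c(O)cc2occ(-c3ccc(O)c(COC)c3OC)c(=O)c2c1O | intermediate
21 | 2-methylprop-1-enylboronic acid | CC(C)=CB(O)O | starting material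
22 | ring A ortho-quinone methide (C6=CH2, C7=O; in situ) | C=C1C(=O)C=C2OC=C(c3ccc(O)c(COC)c3OC)C(=O)C2=C1O | intermediate
23 | 5,7,4'-trihydroxy-2'-methoxy-3'-(methoxymethyl)-6-prenylisoflavone (in situ) | COCc1c(O)ccc(-c2coc3cc(O)c(CC=C(C)C)c(O)c3c2=O)c1OC | intermediate
24 | ring B ortho-quinone methide of 23 (C3'=CH2, C4'=O; in situ) | C=C1C(=O)C=CC(c2coc3cc(O)c(CC=C(C)C)c(O)c3c2=O)=C1OC | intermediate
25 | 2'-methoxylupalbigenin (5,7,4'-trihydroxy-2'-methoxy-6,3'-diprenylisoflavone) | COc1c(-c2coc3cc(O)c(CC=C(C)C)c(O)c3c2=O)ccc(O)c1CC=C(C)C | target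

**Total step count:** 11. **Longest linear sequence:** 9 (steps 1–5 and 8–11). Steps 6 and 7 form the ring B branch.

**Steps most likely to fail**

Step 11 (key step).
- What may go wrong: the unsubstituted quinone methides may dimerise, re-add methanol or be trapped by phenols faster than boron transfers the alkenyl group. The ring B ether may ionise too slowly, and the boronic acid may protodeboronate on long heating.
- Fallback, setting out from 20 and returning at 25, uses palladium catalysis on phenol-masked benzylic bromides.
- Compound 20 is peracetylated (Ac2O, pyridine, DMAP) to 5,7,4'-triacetoxy-2'-methoxy-6,3'-bis(methoxymethyl)isoflavone F1.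
- Both benzylic ethers are exchanged for bromide (AcBr, cat. ZnBr2, CH2Cl2) to give 5,7,4'-triacetoxy-6,3'-bis(bromomethyl)-2'-methoxyisoflavone F2.
- A double Stille coupling with tributyl(2-methylprop-1-enyl)stannane (Pd(PPh3)4, THF, 60 °C, no base) gives 2'-methoxylupalbigenin triacetate F3.
- Brief K2CO3/MeOH treatment then leads to 25.

Step 9.
- What may go wrong: oxidation of the electron-rich ring A phenol, or early loss of the acetal on the future O5 under the acid released, may outrun the aryl shift. Early loss of that acetal would open ring closure through the wrong oxygen.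
- Fallback, setting out from 17 and returning at 19, closes ring C first.
- Compound 17 is isomerised by intramolecular oxa-Michael addition (NaOAc, MeOH, reflux) to racemic 5,7-bis(methoxymethoxy)-6-(methoxymethyl)-2-[2-methoxy-3-(methoxymethyl)-4-(methoxymethoxy)phenyl]chroman-4-one F4, in which the phenol is tied up as the ring ether.
- The 2,3-aryl shift is then brought about by hypervalent iodine oxidation of the flavanone (PhI(OH)OTs, MeCN). This gives 19 as an isolated compound, which is methanolysed as in step 10.

Step 5.
- What may go wrong: lithiation may stray to the benzylic CH2 (followed by Wittig-type rearrangement), or the hindered aryllithium may merely enolise the amide.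
- Fallback, setting out from 6 and returning at 10, brings the acetyl group in through oxygen.
- Compound 6 is acetylated (Ac2O, Et3N, DMAP) to 3,5-bis(methoxymethoxy)-4-(methoxymethyl)phenyl acetate F5 and irradiated (254 nm, MeOH).
- With the para position blocked and both ortho positions equivalent, the photo-Fries rearrangement can deliver only 10, and steps 4 and 5 are bypassed.

**Further compounds**
F1 | step 11 | 5,7,4'-triacetoxy-2'-methoxy-6,3'-bis(methoxymethyl)isoflavone | COCc1c(OC(C)=O)cc2occ(-c3ccc(OC(C)=O)c(COC)c3OC)c(=O)c2c1OC(C)=O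
F2 | step 11 | 5,7,4'-triacetoxy-6,3'-bis(bromomethyl)-2'-methoxyisoflavone | BrCc1c(OC(C)=O)cc2occ(-c3ccc(OC(C)=O)c(CBr)c3OC)c(=O)c2c1OC(C)=O
F3 | step 11 | 2'-methoxylupalbigenin triacetate | COc1c(-c2coc3cc(OC(C)=O)c(CC=C(C)C)c(OC(C)=O)c3c2=O)ccc(OC(C)=O)c1CC=C(C)C
F4 | step 9 | 5,7-bis(methoxymethoxy)-6-(methoxymethyl)-2-[2-methoxy-3-(methoxymethyl)-4-(methoxymethoxy)phenyl]chroman-4-one (racemic) | COCOc1ccc(C2CC(=O)c3c(O2)cc(OCOC)c(COC)c3OCOC)c(OC)c1COC
F5 | step 5 | 3,5-bis(methoxymethoxy)-4-(methoxymethyl)phenyl acetate | COCOc1cc(OC(C)=O)cc(OCOC)c1COC
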